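The epsilon run, at 0.23 M of Z, levels off with L near 65.6 %, while the alpha run, at 0.45 M, stays near 50.2 %. Alpha is the flask in question, followed further here.

| flask | Z | remark | time |
|---|---|---|---|
| alpha | 0.45 M | the very flask that is asked about, followed so far |  |
| epsilon | 0.23 M | run made earlier |  |
| flask | 0.45 M |  | 30 h |

| run | time / h | Q / % | L / % |
|---|---|---|---|
| alpha | 0.333 | 1.3 | 4.8 |
| alpha | 1.00 | 1.0 | 28.4 |
| alpha | 2.00 | 2.3 | 43.1 |
| alpha | 3.00 | 1.0 | 45.8 |
| alpha | 4.00 | 1.5 | 50.2 |
| alpha | 5.00 | 2.1 | 48.8 |
| epsilon | 0.833 | 2.5 | 29.7 |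
| epsilon | 2.50 | 4.0 | 59.0 |
| epsilon | 4.00 | 3.5 | 64.8 |
| epsilon | 6.00 | 2.1 | 64.8 |
| epsilon | 10.0 | 3.2 | 64.9 |
| epsilon | 12.0 | 3.5 | 65.6 |

(scatter of a reading: 1 percentage point)

- share of Q in Q plus L at 8.0 min
- share of Q in Q plus L at 2.0 h
- share of Q in Q plus L at 30 h
- which of Q and L there is more of at 30 h

- percent here means Z units held: one X counts as two
- what may be going on: Z <-> J; J -> D; J -> Q; D <-> G; D -> E; E -> L; 2 Z -> X

Follow one molecule that has reached J and does not return to Z. It either goes to Q or passes to D, and from D the scheme leads through E to L, with G as a detour. Each Q reading scatters by 1 percentage point, so the 7 late readings of both runs are pooled: from 3.00 h in alpha and 4.00 h in epsilon, Q over Q plus L reads 4.01 %. This reading is the fork share, a selectivity, taken here as the molecule's chance of ending as Q. Q per unit of L is then 4.17 %.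

My own curve of the share for the alpha flask starts from L's straight stretch, which rises at 0.354 /h of the charge and runs back to zero at a lag of 0.197 h. At 8.0 min, inside the lag, Q lies one step beyond J and is taken to grow with time, which gives an estimate of 0.197 %. L lies 3 steps beyond J and is taken to grow as the cube of time, which scales the first L reading to an estimate of 0.308 %. The share is therefore estimated at 39.0 %, and on these estimates L passes Q at about 6.40 min. L's line meets its level of 48.3 % at a knee near 1.56 h. Past it, at 2.0 h, Q is estimated near 2.01 % against the reading of 43.1 % L, which gives 4.46 %. The curve then runs into the fork share.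

The forecast gives 30 %, 4.5 % and 4 %, with L ahead: “Q and L both come from J, so their final ratio should be fixed”. At 8.0 min its share is lower than my estimate of 39.0 %, and at the later times the two lie close.

    Z ⇌ J (K = 2.00, k = 0.527 /min)
    J → D (k = 0.0455 /min)
    J → Q (k = 0.00189 /min)
    D ⇌ G (K = 4.10, k = 0.0286 /min)
    D → E (k = 0.358 /min)
    E → L (k = 0.0344 /min)
    2 Z → X (k = 0.407 /M/min)

The flask gives 40.8 % at 8.0 min, 4.48 % at 2.0 h and 3.99 % at 30 h, with L ahead, 51.0 % against 2.12 % of Q. At 30.0 h it holds 46.9 % as X. Taken on the Q plus L of this flask, the fork share of 4.01 % gives 2.13 % of Q. The neighbouring flask at 1.1 M of Z ends with 65.6 % as X and 33.0 % as L, so the same fork gives 1.38 % of Q, and that flask holds 1.37 %.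

The earlier runs and the new flask were computed from invented constants, noise included.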